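**Assumption:** megaphone numbering is used throughout (ring C1 = C=O, C2=C3, C4 bears OMe, C5 = CH2, C6 quaternary; side chain C8 = CH(CH3), C7 = CH(OAc)Ar; allyl C1'–C3'; Ar = 3,4,5-trimethoxyphenyl). The target is the 4R,6R,7R,8S isomer encoded by the structure.

## The problem

Megaphone acetate 24 is a 4-methoxycyclohex-2-enone whose only quaternary carbon, C6, carries an allyl group and the acyclic chain C8(H)(CH3)–C7(H)(OAc)Ar. Ring and arene are joined only through this chain, so no ring fusion relays stereochemistry. C7 (R) and C8 (S) are contiguous and syn and can be made together in one carbonyl addition. C6 (R) is adjacent to C8 and can take instruction only from it. C4 (R) is 1,3 to C6, with its methoxy group cis to the side chain and trans to the allyl group, so C4 and C6 can control each other only in a ring-forming event. The γ-methoxy enone does not survive strong base or hard nucleophiles, the benzylic acetate on an electron-rich arene is lost to alkoxide and ionises in strong acid, and the trimethoxyarene limits the choice of oxidants. The enone and the acetate should therefore appear late and under near-neutral conditions. The enabling feature is that C6 bears two CH2–C arms, C5–C4 of the ring and C1'–C2' of the allyl group. A precursor with two identical CH2CHO arms has no stereocentre at C6, and C6 and C4 become stereogenic together when one arm is drawn into the ring by forming C3–C4.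

## Retrosynthesis

**24 ⇒ 23 ⇒ 22.** The terminal C2'=C3' bond and the O–CH3 bond at C4 are cut. The neighbouring cut, C6–C1' (allylation of a finished cyclohexenone), would have to build the quaternary centre on a base-sensitive γ-alkoxy enone under control of the remote C4. Cutting the alkene instead leaves C6 untouched. The precursor 22 carries the spectator arm as an aldehyde, the oxidation level in which it was made. The forward steps need a base-free O-methylation and a non-basic methylenation that takes an aldehyde in the presence of an enone and an acetate.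

**22 ⇒ 20.** The C3–C4 bond is cut, opening the ring to the bis(2-oxoethyl) (Z)-β-iodo enone 20. Cutting C1–C2 (a vinyl metal onto an acyl donor) or C2=C3 (metathesis) would each require C4 and C6 to be set beforehand. Only the C3–C4 cut creates the C4 carbinol and desymmetrises C6 in the same event. Compound 20 has two stereocentres (C7, C8) instead of four and no ring. The forward reaction needs a C3 vinyl metal that tolerates a ketone, an ester and a second aldehyde, which points to chromium. It must also select the pro-R arm and the aldehyde face that gives 4R.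

**20 ⇒ 18.** The two aldehyde C=O bonds are traced back to the C=C bond of a cyclopentene in 18. The alternative of two separate allyl groups would double the oxidative cleavage and release formaldehyde twice. The cyclopentene stores both arms in one robust, symmetric unit. The forward step needs a cleavage that takes the electron-rich ring alkene and spares the electron-poor iodo enone and the arene.

**18 ⇒ 17 ⇒ 16 ⇒ 15 ⇒ 11 + 12.** The C3–I bond is cut (hydroiodination of ynone 17), then the alkyne C–Si bond (16) and the O-acetyl bond (15), and finally C1–C2, back to spirolactone 11 and trimethylsilylacetylene 12. The lactone serves as acyl donor and as protecting group for the C7 oxygen, which it releases exactly when the acetate is to be installed. An open-chain ester would need separate protection of C7–OH. The forward steps need a single acetylide addition that stops at the ketone and a Z-selective hydroiodination.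

**11 ⇒ 8 + 9.** The C6–C5 and C6–C1' bonds are cut, giving the cis lactone 8 and cis-1,4-dichlorobut-2-ene 9. Because both new bonds end in the same symmetric ring, no stereocontrol at C6 is needed here, unlike a stepwise introduction of two different groups. The forward step needs a double enolate alkylation that closes the five-membered ring in SN2 fashion, not the three-membered ring in SN2' fashion.

**8 ⇒ 6 ⇒ 4 ⇒ 1 + 2.** The lactone is taken back to diol 6 and to homoallylic alcohol 4, and the C7–C8 bond is cut to 3,4,5-trimethoxybenzaldehyde 1 and (Z)-crotylboronate 2. A crotylation sets C7 and C8 together. An aldol route would need an auxiliary and a reduction. The forward step needs the syn diastereomer (from the Z reagent) and one enantiomer (from a chiral Brønsted acid catalyst), which is the only source of absolute configuration in the route.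

## Roads not taken

**Alternative 1:** The cut runs through C7–O and C7–C8 of a temporary tetrahydropyran and through C5–C6 of the carbocycle. The forward key step is a Prins–pinacol cascade to the spiro tetrahydropyran–cyclohex-3-enone A1. SnCl4 would condense the secondary alcohol of the alkylidene cyclopentenyl silyl ether A2 with aldehyde 1. The alkene attacks the oxocarbenium ion through C8, and the C6 cation is quenched by a 1,2-shift of a cyclopentene CH2 that expands the ring.
- Merits: C6, C7 and C8 are set in one step through a chair with the aryl group equatorial, a better-understood control element than the arm choice of step 10. The route is convergent. The chloromethyl carbinol carbon can later be fragmented with zinc to unveil the allyl group and the C7 hydroxyl together.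
- Weak points: A1 has its alkene at C3=C4 and no oxygen at C4. Epoxidation and base-induced opening to the 4-hydroxy enone would be needed, and C4 would rest on the facial selectivity of an epoxidation far from the controlling groups. Oxocarbenium ions from electron-rich aryl aldehydes are prone to oxonia-Cope scrambling and benzylic ionisation under SnCl4, which endangers C7. A2 needs a trisubstituted alkene of defined geometry and a sacrificial stereocentre, and about six steps follow the key step.
- Comparison: this road is better for C6. The chosen plan sets against it that the ring closure itself delivers C4 and the enone, and that only two steps follow.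

**Alternative 2:** The cut is C1–C6 and C4–C5. The forward key step would give the cis-1,4-diacetoxycyclohexene A3 by a Me2AlCl-promoted Diels–Alder reaction of the diene A4 with the 2-substituted acrolein A5.
- Merits: it is the most convergent road. The ring, both ring oxygens, the C2=C3 alkene and the quaternary carbon arise in one step.
- Weak points: an α-branched acrolein and a 1,4-disubstituted diene of modest reactivity form a hindered pair. The Lewis acid can ionise the acetates and the benzylic silyl ether. The facial selectivity (C6 against C8, acyclic 1,2-induction) and the endo/exo selectivity (C4 against C6) are both open, so it has as many unproven selectivities as step 10. Afterwards the formyl group must be homologated by one carbon and methylenated, the two acetates told apart, C1 oxidised, C4 methylated and the silyl group exchanged for acetyl, about eight steps.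
- Comparison: equal in stereochemical uncertainty and better in convergence. The chosen plan sets against it an intramolecular, kinetically favourable closure and a two-step endgame.

**Alternative 3:** The cut is C1–C2. The forward key step would give megaphone A6 directly. Iodine–lithium exchange (t-BuLi) on the (Z)-vinyl iodide of lactone A7 gives a C2 vinyllithium that attacks the lactone carbonyl, closes the cyclohexenone and releases the C7 alkoxide. A7 would come from lactone 8 by alkylation first with the enantiopure iodide A8 and then with allyl bromide, the second group entering trans to the C8 methyl.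
- Merits: C6 is set by the order of two alkylations, a reliable form of control. C4 is imported, no arm has to be chosen, and one acetylation of A6 gives 24.
- Weak points: A8 needs its own synthesis of several steps. It is a β-alkoxy primary iodide (slow SN2, competing elimination), and its (Z)-vinyl iodide is exposed twice to amide base. The closure uses t-BuLi beside a lactone, attacks a carbonyl flanked by a quaternary carbon, and leaves an alkoxide in the flask with the γ-methoxy enone.
- Comparison: this road is better in control of C6 and probably equal in step count once A8 is included. The chosen plan sets against it that all carbons come from four cheap achiral compounds in one linear sequence, that one catalytic step is the sole source of chirality, and that the ring closes under neutral conditions. Its price is the unproven arm selection, so the ordered alkylation of this alternative is kept as the fallback for step 10.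

Key step: step 10

## Route

Step 1
Reactants: 1 3,4,5-trimethoxybenzaldehyde; 2 (Z)-crotylboronic acid pinacol ester
Product: 4 (1R,2S)-2-methyl-1-(3,4,5-trimethoxyphenyl)but-3-en-1-ol, via pinacol borate ester 3 (not isolated)
Conditions: (R)-TRIP phosphoric acid (5 mol %), 4 Å MS, toluene, −30 °C; aq. NaHCO3
Reagents that add atoms: none
Why: Chiral phosphoric acid-catalysed crotylboration through a closed chair transition state, in which the Z geometry of 2 is translated into the syn C7/C8 relationship and the catalyst selects the aldehyde face. The (R)-acid is expected to deliver the 1R carbinol by analogy with its sense for aryl aldehydes, and the antipodal acid is equally available should the sense be opposite.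

Step 2
Reactants: 4 (1R,2S)-2-methyl-1-(3,4,5-trimethoxyphenyl)but-3-en-1-ol
Product: 6 (1R,2S)-2-methyl-1-(3,4,5-trimethoxyphenyl)butane-1,4-diol, via B-alkyl-9-BBN adduct 5 (not isolated)
Conditions: 9-BBN (2.5 equiv), THF, 0 °C → rt; NaOH, H2O2, 0 °C → rt
Reagents that add atoms: hydrogen peroxide, OO
Why: Anti-Markovnikov hydroboration–oxidation of the monosubstituted alkene. The free hydroxyl consumes one equivalent of borane as a borinate, and neither stereocentre is touched.

Step 3
Reactants: 6 (1R,2S)-2-methyl-1-(3,4,5-trimethoxyphenyl)butane-1,4-diol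
Product: 8 (4S,5R)-4-methyl-5-(3,4,5-trimethoxyphenyl)oxolan-2-one (cis lactone), via lactol 7 (not isolated)
Conditions: TEMPO (0.2 equiv), PhI(OAc)2 (2.5 equiv), CH2Cl2, rt
Reagents that add atoms: none
Why: Oxidative lactonisation of a 1,4-diol. The oxoammonium species oxidises the primary alcohol much faster than the secondary one, the hydroxy aldehyde closes to lactol 7, and this is oxidised to the lactone with the cis aryl/methyl relationship retained.

Step 4
Reactants: 8 (4S,5R)-4-methyl-5-(3,4,5-trimethoxyphenyl)oxolan-2-one; 9 cis-1,4-dichlorobut-2-ene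
Product: 11 (3R,4S)-4-methyl-3-(3,4,5-trimethoxyphenyl)-2-oxaspiro[4.4]non-7-en-1-one, via allylic chloride 10 (not isolated)
Conditions: LiN(SiMe3)2 (1.1 equiv), THF, −78 °C; 9 (1.3 equiv), DMPU, −78 → −20 °C; LiN(SiMe3)2 (1.2 equiv), −78 → 0 °C
Reagents that add atoms: none
Why: Double alkylation of a lactone enolate. The first is an intermolecular SN2 reaction, and the second is a 5-exo-tet cycloalkylation that the cis alkene geometry makes possible. C6 is not stereogenic in 11 because its two ring arms are identical, so the facial course of either alkylation is irrelevant.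

Step 5
Reactants: 11 (3R,4S)-4-methyl-3-(3,4,5-trimethoxyphenyl)-2-oxaspiro[4.4]non-7-en-1-one; 12 trimethylsilylacetylene
Product: 15 1-{1-[(1R,2S)-1-hydroxy-1-(3,4,5-trimethoxyphenyl)propan-2-yl]cyclopent-3-en-1-yl}-3-(trimethylsilyl)prop-2-yn-1-one, via lithium trimethylsilylacetylide 13 (not isolated), via spiro hemiketal 14 (not isolated)
Conditions: 12, n-BuLi, THF, −78 °C; 11, −78 → −50 °C; AcOH, −78 °C
Reagents that add atoms: none
Why: Acyl substitution of a lactone by a lithium acetylide. The tetrahedral lithium alkoxide persists at low temperature, so addition stops at the ketone stage. The C7–O bond is not broken, so C7 keeps its configuration. Hydroxy ynone 15 is expected to equilibrate with hemiketal 14, and either form serves in step 6.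

Step 6
Reactants: 15 1-{1-[(1R,2S)-1-hydroxy-1-(3,4,5-trimethoxyphenyl)propan-2-yl]cyclopent-3-en-1-yl}-3-(trimethylsilyl)prop-2-yn-1-one
Product: 16 (1R,2S)-2-{1-[3-(trimethylsilyl)prop-2-ynoyl]cyclopent-3-en-1-yl}-1-(3,4,5-trimethoxyphenyl)propyl acetate
Conditions: Ac2O, pyridine, DMAP (cat.), CH2Cl2, 0 °C → rt
Reagents that add atoms: acetic anhydride, CC(=O)OC(C)=O
Why: DMAP-catalysed acylation of the secondary benzylic alcohol. The open-chain tautomer is acylated far faster than the tertiary hemiketal hydroxyl, so the ring–chain equilibrium drains into 16.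

Step 7
Reactants: 16 (1R,2S)-2-{1-[3-(trimethylsilyl)prop-2-ynoyl]cyclopent-3-en-1-yl}-1-(3,4,5-trimethoxyphenyl)propyl acetate
Product: 17 (1R,2S)-2-[1-(prop-2-ynoyl)cyclopent-3-en-1-yl]-1-(3,4,5-trimethoxyphenyl)propyl acetate
Conditions: Na2B4O7·10H2O, MeOH–H2O, rt, short reaction time
Reagents that add atoms: none
Why: Protodesilylation of an alkynyl ketone under the weakly basic borate buffer. It is mild enough to leave the acetate in place and to avoid conjugate addition of methoxide to the terminal ynone.

Step 8
Reactants: 17 (1R,2S)-2-[1-(prop-2-ynoyl)cyclopent-3-en-1-yl]-1-(3,4,5-trimethoxyphenyl)propyl acetate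
Product: 18 (1R,2S)-2-{1-[(2Z)-3-iodoprop-2-enoyl]cyclopent-3-en-1-yl}-1-(3,4,5-trimethoxyphenyl)propyl acetate
Conditions: NaI, AcOH, MeCN, 0 °C → rt, dark
Reagents that add atoms: sodium iodide, [Na+].[I-]
Why: Conjugate hydroiodination of an ynone. Iodide adds to the β-carbon and the allenol is protonated anti to iodine, so the Z isomer is the kinetic product. Short exposure at low temperature in the dark is meant to prevent Z to E isomerisation and ionisation of the benzylic acetate.

Step 9
Reactants: 18 (1R,2S)-2-{1-[(2Z)-3-iodoprop-2-enoyl]cyclopent-3-en-1-yl}-1-(3,4,5-trimethoxyphenyl)propyl acetate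
Product: 20 (1R,2S,5Z)-6-iodo-2-methyl-4-oxo-3,3-bis(2-oxoethyl)-1-(3,4,5-trimethoxyphenyl)hex-5-en-1-yl acetate, via methoxy hydroperoxide 19 (not isolated)
Conditions: O3, CH2Cl2–MeOH (4:1), NaHCO3, −78 °C, Sudan Red 7B end point; Me2S, −78 °C → rt
Reagents that add atoms: ozone, [O-][O+]=O
Why: Ozonolysis with reductive work-up. The strained cis-disubstituted ring alkene reacts far faster than the electron-poor iodo enone or the arene, and the dye marks the end point. Both arms emerge as identical CH2CHO groups, so C6 is prochiral in 20.

Step 10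
Reactants: 20 (1R,2S,5Z)-6-iodo-2-methyl-4-oxo-3,3-bis(2-oxoethyl)-1-(3,4,5-trimethoxyphenyl)hex-5-en-1-yl acetate
Product: 22 (1R,2S)-2-[(1S,5R)-5-hydroxy-2-oxo-1-(2-oxoethyl)cyclohex-3-en-1-yl]-1-(3,4,5-trimethoxyphenyl)propyl acetate, via vinylchromium dichloride 21 (not isolated)
Conditions: CrCl2 (6 equiv), NiCl2 (1 mol %), degassed DMSO, 0.005 M, rt; aq. NH4Cl
Reagents that add atoms: none
Why: Divalent chromium reduces NiCl2 to zerovalent nickel, which inserts into the C3–I bond, and transmetallation gives the trivalent vinylchromium 21, which tolerates the ketone, the acetate and the second aldehyde. The closest known reaction type is the intramolecular Nozaki–Hiyama–Kishi coupling of (Z)-β-iodo enones with tethered aldehydes to give 4-hydroxycycloalk-2-enones. The ring closes by 6-exo-trig attack of C3 on one aldehyde carbon through a half-chair that already contains the Z C2=C3 bond, and the four-centre C3–Cr···O=C4 array holds the aldehyde oxygen near the enone plane, that is pseudo-equatorial. C4 is therefore set relative to C6 by the ring: with the branched C8 chain pseudo-equatorial on C6 and the spectator arm axial, the oxygen is cis to the side chain, as in 24. C6 becomes stereogenic through the choice of arm, closure of the pro-R arm gives the required centre, and the only element that can make this choice is the adjacent C8 stereocentre. The working model places the C8 hydrogen beside the C1 carbonyl oxygen, the methyl group anti to C1 and the C7 branch on the ring face opposite the axial arm, whereas closure of the pro-S arm with the same arrangement would push the methyl group between the carbonyl and the axial arm. The step thus needs arm selectivity and 4R facial selectivity, which the ring geometry couples, and the model that predicts the desired 4R,6S outcome is plausible but unproven. High dilution and a very low nickel loading are chosen to suppress intermolecular coupling and homocoupling of the iodo enone.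

Step 11
Reactants: 22 (1R,2S)-2-[(1S,5R)-5-hydroxy-2-oxo-1-(2-oxoethyl)cyclohex-3-en-1-yl]-1-(3,4,5-trimethoxyphenyl)propyl acetate
Product: 23 (1R,2S)-2-[(1S,5R)-5-methoxy-2-oxo-1-(2-oxoethyl)cyclohex-3-en-1-yl]-1-(3,4,5-trimethoxyphenyl)propyl acetate
Conditions: MeOTf, 2,6-di-tert-butyl-4-methylpyridine, CH2Cl2, 0 °C → rt
Reagents that add atoms: methyl trifluoromethanesulfonate, COS(=O)(=O)C(F)(F)F
Why: O-Alkylation of a secondary allylic alcohol with a hard methylating agent and a non-nucleophilic hindered base. No alkoxide is formed, so the γ-oxygenated enone, the enolisable aldehyde and the acetate are not exposed to base, and C4 keeps its configuration because the C–O bond is not broken.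

Step 12
Reactants: 23 (1R,2S)-2-[(1S,5R)-5-methoxy-2-oxo-1-(2-oxoethyl)cyclohex-3-en-1-yl]-1-(3,4,5-trimethoxyphenyl)propyl acetate
Product: 24 megaphone acetate, (1R,2S)-2-[(1R,5R)-5-methoxy-2-oxo-1-(prop-2-en-1-yl)cyclohex-3-en-1-yl]-1-(3,4,5-trimethoxyphenyl)propyl acetate
Conditions: Zn, CH2I2, Ti(OiPr)4, THF, 0 °C → rt
Reagents that add atoms: diiodomethane, ICI
Why: Takai-type methylenation with a geminal dizinc reagent moderated by Ti(OiPr)4, which is non-basic and takes aldehydes in preference to ketones and esters. The hindered conjugated C1 carbonyl and the acetate should be untouched, and the CH2CHO arm becomes the allyl group.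

## Compound list

1 | 3,4,5-trimethoxybenzaldehyde | COc1cc(C=O)cc(OC)c1OC | starting material
2 | (Z)-crotylboronic acid pinacol ester, 2-[(2Z)-but-2-en-1-yl]-4,4,5,5-tetramethyl-1,3,2-dioxaborolane | C/C=C\CB1OC(C)(C)C(C)(C)O1 | starting material
3 | pinacol borate ester of alcohol 4 (O-boryl homoallylic alcohol) | C=C[C@H](C)[C@@H](OB1OC(C)(C)C(C)(C)O1)c1cc(OC)c(OC)c(OC)c1 | intermediate (not isolated)
4 | (1R,2S)-2-methyl-1-(3,4,5-trimethoxyphenyl)but-3-en-1-ol (syn) | C=C[C@H](C)[C@@H](O)c1cc(OC)c(OC)c(OC)c1 | intermediate
5 | B-alkyl-9-BBN adduct of 4, with the C7 oxygen as its 9-BBN borinate | B1(CC[C@H](C)[C@@H](OB2C3CCCC2CCC3)c2cc(OC)c(OC)c(OC)c2)C2CCCC1CCC2 | intermediate (not isolated)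
6 | (1R,2S)-2-methyl-1-(3,4,5-trimethoxyphenyl)butane-1,4-diol | OCC[C@H](C)[C@@H](O)c1cc(OC)c(OC)c(OC)c1 | intermediate
7 | (4S,5R)-4-methyl-5-(3,4,5-trimethoxyphenyl)oxolan-2-ol (lactol, both anomers) | OC1C[C@H](C)[C@H](c2cc(OC)c(OC)c(OC)c2)O1 | intermediate (not isolated)
8 | (4S,5R)-4-methyl-5-(3,4,5-trimethoxyphenyl)oxolan-2-one (cis lactone) | O=C1C[C@H](C)[C@H](c2cc(OC)c(OC)c(OC)c2)O1 | intermediate
9 | cis-1,4-dichlorobut-2-ene | ClC/C=C\CCl | starting material
10 | (4S,5R)-3-[(2Z)-4-chlorobut-2-en-1-yl]-4-methyl-5-(3,4,5-trimethoxyphenyl)oxolan-2-one (C3 epimers) | O=C1C(C/C=C\CCl)[C@H](C)[C@H](c2cc(OC)c(OC)c(OC)c2)O1 | intermediate (not isolated)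
11 | (3R,4S)-4-methyl-3-(3,4,5-trimethoxyphenyl)-2-oxaspiro[4.4]non-7-en-1-one | O=C1C2(CC=CC2)[C@H](C)[C@H](c2cc(OC)c(OC)c(OC)c2)O1 | intermediate
12 | trimethylsilylacetylene | C#C[Si](C)(C)C | starting material
13 | lithium trimethylsilylacetylide | [Li]C#C[Si](C)(C)C | intermediate (not isolated)
14 | (3R,4S)-4-methyl-3-(3,4,5-trimethoxyphenyl)-1-[(trimethylsilyl)ethynyl]-2-oxaspiro[4.4]non-7-en-1-ol (hemiketal, C1 epimers) | OC1(C#C[Si](C)(C)C)C2(CC=CC2)[C@H](C)[C@H](c2cc(OC)c(OC)c(OC)c2)O1 | intermediate (not isolated)
15 | 1-{1-[(1R,2S)-1-hydroxy-1-(3,4,5-trimethoxyphenyl)propan-2-yl]cyclopent-3-en-1-yl}-3-(trimethylsilyl)prop-2-yn-1-one | C[Si](C)(C)C#CC(=O)C1(CC=CC1)[C@H](C)[C@@H](O)c1cc(OC)c(OC)c(OC)c1 | intermediate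
16 | (1R,2S)-2-{1-[3-(trimethylsilyl)prop-2-ynoyl]cyclopent-3-en-1-yl}-1-(3,4,5-trimethoxyphenyl)propyl acetate | C[Si](C)(C)C#CC(=O)C1(CC=CC1)[C@H](C)[C@@H](OC(C)=O)c1cc(OC)c(OC)c(OC)c1 | intermediate
17 | (1R,2S)-2-[1-(prop-2-ynoyl)cyclopent-3-en-1-yl]-1-(3,4,5-trimethoxyphenyl)propyl acetate | C#CC(=O)C1(CC=CC1)[C@H](C)[C@@H](OC(C)=O)c1cc(OC)c(OC)c(OC)c1 | intermediate
18 | (1R,2S)-2-{1-[(2Z)-3-iodoprop-2-enoyl]cyclopent-3-en-1-yl}-1-(3,4,5-trimethoxyphenyl)propyl acetate | I/C=C\C(=O)C1(CC=CC1)[C@H](C)[C@@H](OC(C)=O)c1cc(OC)c(OC)c(OC)c1 | intermediate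
19 | (1R,2S,5Z)-3-(2-hydroperoxy-2-methoxyethyl)-6-iodo-2-methyl-4-oxo-3-(2-oxoethyl)-1-(3,4,5-trimethoxyphenyl)hex-5-en-1-yl acetate (isomers at C3 and the peroxyacetal carbon) | O=CCC(CC(OC)OO)([C@H](C)[C@@H](OC(C)=O)c1cc(OC)c(OC)c(OC)c1)C(=O)/C=C\I | intermediate (not isolated)
20 | (1R,2S,5Z)-6-iodo-2-methyl-4-oxo-3,3-bis(2-oxoethyl)-1-(3,4,5-trimethoxyphenyl)hex-5-en-1-yl acetate | O=CCC(CC=O)([C@H](C)[C@@H](OC(C)=O)c1cc(OC)c(OC)c(OC)c1)C(=O)/C=C\I | intermediate
21 | (Z)-vinylchromium dichloride derived from 20 (CrCl2 in place of iodine at C3) | O=CCC(CC=O)([C@H](C)[C@@H](OC(C)=O)c1cc(OC)c(OC)c(OC)c1)C(=O)/C=C\[Cr](Cl)Cl | intermediate (not isolated)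
22 | (1R,2S)-2-[(1S,5R)-5-hydroxy-2-oxo-1-(2-oxoethyl)cyclohex-3-en-1-yl]-1-(3,4,5-trimethoxyphenyl)propyl acetate | O=CC[C@]1([C@H](C)[C@@H](OC(C)=O)c2cc(OC)c(OC)c(OC)c2)C[C@@H](O)C=CC1=O | intermediate
23 | (1R,2S)-2-[(1S,5R)-5-methoxy-2-oxo-1-(2-oxoethyl)cyclohex-3-en-1-yl]-1-(3,4,5-trimethoxyphenyl)propyl acetate | O=CC[C@]1([C@H](C)[C@@H](OC(C)=O)c2cc(OC)c(OC)c(OC)c2)C[C@@H](OC)C=CC1=O | intermediate
24 | megaphone acetate, (1R,2S)-2-[(1R,5R)-5-methoxy-2-oxo-1-(prop-2-en-1-yl)cyclohex-3-en-1-yl]-1-(3,4,5-trimethoxyphenyl)propyl acetate | C=CC[C@]1([C@H](C)[C@@H](OC(C)=O)c2cc(OC)c(OC)c(OC)c2)C[C@@H](OC)C=CC1=O | target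

## Step count and risks

Total: 12 steps. Longest linear sequence: 12 steps, from aldehyde 1.

**Step 10 (key step).** The most likely failure is poor discrimination between the two diastereotopic aldehyde arms, possibly together with competing placement of the side chain axial in the closing half-chair. Up to four diastereomers of 22 could then form, since the influence of the single C8 centre on a quaternary neighbour is modest. Within the step, a chiral sulfonamide ligand on chromium can be screened in both enantiomeric forms to reinforce the 4R carbinol, which the diequatorial closure ties to the pro-R arm.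

The fallback abandons the arm choice and fixes C6 by the order of two alkylations. It sets out from lactone 8 and returns at 24.
- Lactone 8 would be alkylated with 1-bromo-3-methylbut-2-ene (LiN(SiMe3)2, THF, −78 °C) to the 3-prenyl lactone F1.
- A second alkylation with allyl bromide (LiN(SiMe3)2, DMPU) would give the 3-allyl-3-prenyl lactone F2. The allyl group enters trans to the C8 methyl and C7 aryl groups, which is the C6 configuration of 24.
- The operations of steps 5 to 8 would follow: acetylide 13 to the hydroxy trimethylsilyl ynone F3, acetylation to the acetoxy trimethylsilyl ynone F4, desilylation to the terminal ynone F5, and hydroiodination to the (Z)-β-iodo enone F6.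
- The more electron-rich trisubstituted alkene would be epoxidised selectively with mCPBA to the epoxide F7 and cleaved with H5IO6 to the mono-aldehyde F8.
- Closure under the conditions of step 10, now with one aldehyde and only the C4 face to control, would give the 6-allyl-4-hydroxy enone F9. Methylation as in step 11 gives 24.

**Step 4.** The second alkylation may close in SN2' fashion to a vinylcyclopropane, or the mono-alkylated enolate may react intermolecularly or the allylic chloride eliminate, because the new bond is made at a carbon next to a branched centre. The fallback sets out from 8 and returns at 11. Two successive allylations (LiN(SiMe3)2, allyl bromide; then LiN(SiMe3)2, DMPU, allyl bromide) would lead through the 3-allyl lactone F10 to the 3,3-diallyl lactone F11. Ring-closing metathesis with the second-generation Grubbs catalyst (CH2Cl2, 40 °C) would then form the cyclopentene of 11.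

**Step 5.** Addition to the carbonyl flanked by the spiro carbon may be slow. If the tetrahedral intermediate collapses before the quench, a second acetylide adds to the liberated ynone. The fallback sets out from 11 and returns at 15.
- MeNH(OMe)·HCl and AlMe3 would open 11 to the hydroxy Weinreb amide F12.
- Immediate silylation (Et3SiOTf, 2,6-lutidine) would give the triethylsilyl ether amide F13, which cannot relactonise.
- Acetylide 13 would add once to give the triethylsilyl ether ynone F14.
- PPTS in MeOH would remove the triethylsilyl group to give 15.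

**Step 9.** Over-oxidation of the electron-rich arene, attack of ozone on the vinyl iodide, or Z to E isomerisation of the iodo enone during the reductive work-up may erode the dialdehyde. The fallback sets out from 18 and returns at 20. Dihydroxylation of the ring alkene with catalytic OsO4 and N-methylmorpholine N-oxide, which favours the electron-rich alkene, would give the cis-diol F15. Glycol cleavage with NaIO4 in aqueous THF would give 20.

## Further compounds

F1 | step 10 | (4S,5R)-4-methyl-3-(3-methylbut-2-en-1-yl)-5-(3,4,5-trimethoxyphenyl)oxolan-2-one (C3 epimers) | O=C1C(CC=C(C)C)[C@H](C)[C@H](c2cc(OC)c(OC)c(OC)c2)O1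
F2 | step 10 | (3R,4S,5R)-4-methyl-3-(3-methylbut-2-en-1-yl)-3-(prop-2-en-1-yl)-5-(3,4,5-trimethoxyphenyl)oxolan-2-one | O=C1[C@](CC=C)(CC=C(C)C)[C@H](C)[C@H](c2cc(OC)c(OC)c(OC)c2)O1
F3 | step 10 | hydroxy trimethylsilyl ynone from F2 (C6 bearing allyl and prenyl, free C7 hydroxyl) | C[Si](C)(C)C#CC(=O)[C@](CC=C)(CC=C(C)C)[C@H](C)[C@@H](O)c1cc(OC)c(OC)c(OC)c1
F4 | step 10 | acetoxy trimethylsilyl ynone (C7 acetate of F3) | C[Si](C)(C)C#CC(=O)[C@](CC=C)(CC=C(C)C)[C@H](C)[C@@H](OC(C)=O)c1cc(OC)c(OC)c(OC)c1
F5 | step 10 | terminal ynone (desilylated F4) | C#CC(=O)[C@](CC=C)(CC=C(C)C)[C@H](C)[C@@H](OC(C)=O)c1cc(OC)c(OC)c(OC)c1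
F6 | step 10 | (Z)-β-iodo enone with allyl and prenyl on C6 | I/C=C\C(=O)[C@](CC=C)(CC=C(C)C)[C@H](C)[C@@H](OC(C)=O)c1cc(OC)c(OC)c(OC)c1
F7 | step 10 | epoxide of the prenyl group of F6 (epimers at the epoxide carbon) | I/C=C\C(=O)[C@](CC=C)(CC1OC1(C)C)[C@H](C)[C@@H](OC(C)=O)c1cc(OC)c(OC)c(OC)c1
F8 | step 10 | (Z)-β-iodo enone with allyl and 2-oxoethyl on C6 (mono-aldehyde) | I/C=C\C(=O)[C@](CC=C)(CC=O)[C@H](C)[C@@H](OC(C)=O)c1cc(OC)c(OC)c(OC)c1
F9 | step 10 | (1R,2S)-2-[(1R,5R)-5-hydroxy-2-oxo-1-(prop-2-en-1-yl)cyclohex-3-en-1-yl]-1-(3,4,5-trimethoxyphenyl)propyl acetate | C=CC[C@]1([C@H](C)[C@@H](OC(C)=O)c2cc(OC)c(OC)c(OC)c2)C[C@@H](O)C=CC1=O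
F10 | step 4 | (4S,5R)-4-methyl-3-(prop-2-en-1-yl)-5-(3,4,5-trimethoxyphenyl)oxolan-2-one (C3 epimers) | O=C1C(CC=C)[C@H](C)[C@H](c2cc(OC)c(OC)c(OC)c2)O1
F11 | step 4 | (4S,5R)-4-methyl-3,3-di(prop-2-en-1-yl)-5-(3,4,5-trimethoxyphenyl)oxolan-2-one | O=C1C(CC=C)(CC=C)[C@H](C)[C@H](c2cc(OC)c(OC)c(OC)c2)O1
F12 | step 5 | 1-[(1R,2S)-1-hydroxy-1-(3,4,5-trimethoxyphenyl)propan-2-yl]-N-methoxy-N-methylcyclopent-3-ene-1-carboxamide | CON(C)C(=O)C1(CC=CC1)[C@H](C)[C@@H](O)c1cc(OC)c(OC)c(OC)c1
F13 | step 5 | triethylsilyl ether of F12 | CON(C)C(=O)C1(CC=CC1)[C@H](C)[C@@H](O[Si](CC)(CC)CC)c1cc(OC)c(OC)c(OC)c1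
F14 | step 5 | triethylsilyl ether of hydroxy ynone 15 | C[Si](C)(C)C#CC(=O)C1(CC=CC1)[C@H](C)[C@@H](O[Si](CC)(CC)CC)c1cc(OC)c(OC)c(OC)c1
F15 | step 9 | cis-3,4-dihydroxycyclopentane analogue of 18 (both face isomers) | I/C=C\C(=O)C1(C[C@H](O)[C@H](O)C1)[C@H](C)[C@@H](OC(C)=O)c1cc(OC)c(OC)c(OC)c1
A1 | alternative 1 | spiro tetrahydropyran–cyclohex-3-enone from the Prins–pinacol cascade | ClC[C@@H]1C[C@@]2(CC=CCC2=O)[C@H](C)[C@H](c3cc(OC)c(OC)c(OC)c3)O1
A2 | alternative 1 | 1-chloro-4-[1-(trimethylsilyloxy)cyclopent-3-en-1-yl]hex-4-en-2-ol with the methyl group cis to the CH2 arm (Prins–pinacol substrate) | ClC[C@@H](O)C/C(=C\C)C1(O[Si](C)(C)C)CC=CC1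
A3 | alternative 2 | cis-1,4-diacetoxycyclohex-2-ene with formyl and silyloxy side chain on C6 | O=C[C@]1([C@H](C)[C@@H](O[Si](C)(C)C(C)(C)C)c2cc(OC)c(OC)c(OC)c2)C[C@@H](OC(C)=O)C=C[C@H]1OC(C)=O
A4 | alternative 2 | (1E,3E)-buta-1,3-diene-1,4-diyl diacetate | CC(=O)O/C=C/C=C/OC(C)=O
A5 | alternative 2 | (3S,4R)-4-[(tert-butyldimethylsilyl)oxy]-3-methyl-2-methylidene-4-(3,4,5-trimethoxyphenyl)butanal | C=C(C=O)[C@H](C)[C@@H](O[Si](C)(C)C(C)(C)C)c1cc(OC)c(OC)c(OC)c1
A6 | alternative 3 | megaphone | C=CC[C@]1([C@H](C)[C@@H](O)c2cc(OC)c(OC)c(OC)c2)C[C@@H](OC)C=CC1=O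
A7 | alternative 3 | cis lactone with allyl and (2R,3Z)-4-iodo-2-methoxybut-3-en-1-yl on C6 | O=C1[C@](CC=C)(C[C@@H](OC)/C=C\I)[C@H](C)[C@H](c2cc(OC)c(OC)c(OC)c2)O1
A8 | alternative 3 | (1Z,3S)-1,4-diiodo-3-methoxybut-1-ene | IC[C@@H](OC)/C=C\I
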